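Numbering: C1 methyl-bearing ring-fusion carbon, C4 isopropyl carbinol, C5 ring-fusion CH, C6 ester carbon, C7 CH2, C8 methyl carbinol, C9=C10 alkene. C9 is excised as dibromocarbene, so the precursor is a trans-hydrindane whose C8–C10 bond carries a dibromocyclopropane and whose C6 oxygen already bears the O-silyl vanillate. Silver-induced electrocyclic opening turns the six-membered ring into the cycloheptene and generates the C8–C9–C10 allyl cation; the C6 ester carbonyl, 1,3 to C8, captures C8 on its own face through a six-membered dioxanylium ion, delivering the ring, the C9=C10 alkene and the cis C8 carbinol in one operation. The hydrindene comes from an intramolecular Diels–Alder reaction.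

Key step: step 11

Remarks on the chemistry:
- "Me face" is the face of the C1 methyl and "H face" the face of H5. The target has C4–OH on the Me face and isopropyl, C6–O and C8–OH on the H face.
- Structures 21 and 23 were checked against the target: C1, C4, C5 and C6 agree, as does C8 in 23, and no correction is needed. The cyclopropane of 21 lies on the H face; C8 and C10 lose this configuration in step 11.
- C4–OH is left free in 21: C4 and C10 are anti across the trans ring fusion, so this hydroxyl cannot reach the cation.
- Assumption: in step 5 the (R,R)-salen ligand, (R,R)-N,N'-bis(3,5-di-tert-butylsalicylidene)cyclohexane-1,2-diamine, is taken to give the 4R carbinol (C3 of the nonadienynol name); if the sense is the opposite, its antipode is used.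

Step 1
Reactants: 1 methacrolein; 2 isopropenylmagnesium bromide
Product: 3 2,4-dimethylpenta-1,4-dien-3-ol
Conditions: THF, −78 → 0 °C; aq NH4Cl
Reagents that add atoms: none
Why: Grignard 1,2-addition to the enal carbonyl is fast at low temperature and gives the symmetrical bis-allylic alcohol, so no stereocentre arises.

Step 2
Reactants: 3 2,4-dimethylpenta-1,4-dien-3-ol; 4 triethyl orthoacetate
Product: 6 ethyl (4E)-4,6-dimethylhepta-4,6-dienoate, via ketene acetal 5 (not isolated)
Conditions: EtCO2H (cat.), 135 °C, EtOH distilled off
Reagents that add atoms: none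
Why: Johnson–Claisen rearrangement: the chair [3,3] shift with the spectator isopropenyl group equatorial should give the E trisubstituted alkene, which places the future tether trans to C8 across C1=C10 and the C1 methyl inside the diene.

Step 3
Reactants: 6 ethyl (4E)-4,6-dimethylhepta-4,6-dienoate
Product: 7 (4E)-N-methoxy-N,4,6-trimethylhepta-4,6-dienamide
Conditions: MeNH(OMe)·HCl, LiHMDS, THF, −78 → −10 °C
Reagents that add atoms: N,O-dimethylhydroxylamine hydrochloride, CNOC.Cl
Why: Weinreb amidation: the lithium amide of N,O-dimethylhydroxylamine displaces ethoxide from the unhindered ester, and the diene is inert to the base.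

Step 4
Reactants: 7 (4E)-N-methoxy-N,4,6-trimethylhepta-4,6-dienamide; 8 isopropylmagnesium chloride
Product: 9 (6E)-2,6,8-trimethylnona-6,8-dien-3-one
Conditions: THF, 0 °C; aq NH4Cl
Reagents that add atoms: none
Why: Weinreb ketone synthesis: the chelated tetrahedral adduct survives until work-up, so addition stops at the isopropyl ketone.

Step 5
Reactants: 9 (6E)-2,6,8-trimethylnona-6,8-dien-3-one; 10 trimethylsilylacetylene
Product: 12 (3R,6E)-6,8-dimethyl-3-(propan-2-yl)nona-6,8-dien-1-yn-3-ol, via silylalkyne 11 (not isolated)
Conditions: Me2Zn, (R,R)-salen ligand (20 mol %), toluene, rt; work-up; then K2CO3 (cat.), MeOH, rt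
Reagents that add atoms: none
Why: Catalytic enantioselective alkynylzinc addition to a dialkyl ketone: the Zn(salen) complex holds the ketone and the zinc acetylide formed from Me2Zn and 10, the ligand tells the branched isopropyl group from the unbranched chain and so sets C4, and methanolic carbonate then cleaves the alkynyl C–Si bond.

Step 6
Reactants: 12 (3R,6E)-6,8-dimethyl-3-(propan-2-yl)nona-6,8-dien-1-yn-3-ol
Product: 13 (1E,3R,6E)-6,8-dimethyl-3-(propan-2-yl)-1-(4,4,5,5-tetramethyl-1,3,2-dioxaborolan-2-yl)nona-1,6,8-trien-3-ol
Conditions: B2pin2, CuCl (5 mol %), Xantphos, NaOtBu (cat.), MeOH (2 equiv), THF, rt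
Reagents that add atoms: bis(pinacolato)diboron, CC1(C)OB(OC1(C)C)B1OC(C)(C)C(C)(C)O1
Why: Copper-catalysed protoboration: syn addition of Cu–Bpin across the terminal alkyne with boron at the unhindered terminus, then protonation by methanol, gives the E alkenylboronate; the protic medium tolerates the free tertiary hydroxyl and the diene reacts more slowly than the alkyne.

Step 7
Reactants: 13 (1E,3R,6E)-alkenylboronate triene
Product: 15 trans-hydrindene 4,6-diol (C1 methyl and H5 trans; C8=C10 alkene with methyl on C8; C4–OH on the Me face and isopropyl on the H face; C6–OH on the H face), via boronate cycloadduct 14 (not isolated)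
Conditions: toluene (0.02 M), BHT, 180 °C, sealed silanised vessel; then THF, aq NaOH, 30% H2O2, 0 °C → rt
Reagents that add atoms: hydrogen peroxide, OO
Why: Thermal type 1 intramolecular Diels–Alder reaction: the E alkenylboronate fixes H5 and boron cis, the tether-anti (boron-endo) transition state gives the trans ring fusion, the C4 centre should keep its isopropyl group away from the inside C1 methyl and thereby sets C1, C5 and C6 relative to C4, and alkaline peroxide oxidises the C–B bond with retention.

Step 8
Reactants: 16 vanillic acid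
Product: 18 4-[(tert-butyldimethylsilyl)oxy]-3-methoxybenzoic acid, via bis-silyl derivative 17 (not isolated)
Conditions: TBSCl (2.3 equiv), imidazole, DMF, rt; then AcOH/THF/H2O, rt
Reagents that add atoms: tert-butyldimethylsilyl chloride, CC(C)(C)[Si](C)(C)Cl
Why: Standard phenol protection: both acidic groups are silylated and the labile silyl ester is then hydrolysed selectively, leaving the aryl silyl ether.

Step 9
Reactants: 15 trans-hydrindene 4,6-diol; 18 4-[(tert-butyldimethylsilyl)oxy]-3-methoxybenzoic acid
Product: 19 C6 O-silyl vanillate of the hydrindene diol (C4–OH free)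
Conditions: EDC·HCl, DMAP, CH2Cl2, rt
Reagents that add atoms: none
Why: Steglich esterification: the acylpyridinium intermediate acylates the secondary C6 hydroxyl, while the tertiary C4 hydroxyl, flanked by isopropyl and the ring fusion, should not react.

Step 10
Reactants: 19 C6 O-silyl vanillate of the hydrindene diol; 20 phenyl(tribromomethyl)mercury
Product: 21 dibromocyclopropane-fused trans-hydrindane O-silyl vanillate (CBr2 bridging C8 and C10 on the H face)
Conditions: benzene, 80 °C
Reagents that add atoms: none
Why: Neutral thermal dibromocarbene transfer spares the ester, the aryl silyl ether and the hindered tertiary alcohol; cheletropic syn addition to the trisubstituted C8=C10 alkene should occur anti to the pseudoaxial C1 methyl.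

Step 11
Reactants: 21 dibromocyclopropane-fused trans-hydrindane O-silyl vanillate
Product: 23 9-bromo derivative of the O-silyl target (C6 ester, C8–OH cis to it, C9-bromo C9=C10 alkene), via dioxanylium ion 22 (not isolated)
Conditions: AgClO4 (2.5 equiv), CaCO3, acetone/H2O 9:1, 0 °C → rt, dark
Reagents that add atoms: water, O
Why: Silver ion abstracts the endo bromide (the one lying over the six-membered ring) while the C8–C10 bond opens in a disrotatory two-electron electrocyclic process, giving the cis 2-bromoallyl cation C8–C9–C10 inside the enlarged ring. The closest known reaction type is the silver-promoted electrocyclic ring expansion of ring-fused gem-dibromocyclopropanes to 2-bromocycloalk-2-enyl derivatives with capture of the cation by a tethered oxygen nucleophile. The cycloheptene forms by ring expansion, that is by cleavage of the bond shared by the three- and six-membered rings, and the transient dioxanylium ring of 22 closes by 6-exo attack of the ester carbonyl oxygen on the cationic C8 terminus. The new C8 stereocentre is set by this delivery, since the carbonyl oxygen can reach C8 only on the face of the C6–O bond; water then adds to the acyl carbon and the hemi-orthoester should collapse to the C6 ester and the C8 alcohol. The step needs site selectivity for C8 over C10 and internal capture ahead of external water or proton loss: C8 is the tertiary, better stabilised terminus within reach of a six-membered cyclic ion, whereas C10 is neopentyl and would need an eight-membered one. CaCO3 removes the perchloric acid so that the silyl ether and the tertiary allylic alcohol survive.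

Step 12
Reactants: 23 9-bromo derivative of the O-silyl target
Product: 24 O-silyl target
Conditions: (Me3Si)3SiH, AIBN, toluene, 85 °C
Reagents that add atoms: none
Why: Radical chain hydrodebromination: the silyl radical abstracts the vinylic bromine and the sp2 radical at C9 takes hydrogen from the silane faster than any 1,4-hydrogen shift open to it, while esters, alcohols and the silyl ether are inert.

Step 13
Reactants: 24 O-silyl target
Product: 25 CNP0243386.4 (target)
Conditions: TBAF, AcOH, THF, 0 °C
Reagents that add atoms: none
Why: Standard fluoride desilylation of the aryl silyl ether; acetic acid buffers the phenoxide so that the vanillate ester and the cis-1,3 hydroxy ester pair are not disturbed.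

Compound list
1 | methacrolein | C=C(C)C=O | starting material
2 | isopropenylmagnesium bromide | C=C(C)[Mg]Br | starting material
3 | 2,4-dimethylpenta-1,4-dien-3-ol | C=C(C)C(O)C(C)=C | intermediate
4 | triethyl orthoacetate | CC(OCC)(OCC)OCC | starting material
5 | 3-[(1-ethoxyethenyl)oxy]-2,4-dimethylpenta-1,4-diene (ketene acetal) | C=C(OCC)OC(C(C)=C)C(C)=C | intermediate (not isolated)
6 | ethyl (4E)-4,6-dimethylhepta-4,6-dienoate | C=C(C)/C=C(C)/CCC(=O)OCC | intermediate
7 | (4E)-N-methoxy-N,4,6-trimethylhepta-4,6-dienamide | C=C(C)/C=C(C)/CCC(=O)N(C)OC | intermediate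
8 | isopropylmagnesium chloride | CC(C)[Mg]Cl | starting material
9 | (6E)-2,6,8-trimethylnona-6,8-dien-3-one | C=C(C)/C=C(C)/CCC(=O)C(C)C | intermediate
10 | trimethylsilylacetylene | C#C[Si](C)(C)C | starting material
11 | (3R,6E)-6,8-dimethyl-3-(propan-2-yl)-1-(trimethylsilyl)nona-6,8-dien-1-yn-3-ol | C=C(C)/C=C(C)/CC[C@@](O)(C(C)C)C#C[Si](C)(C)C | intermediate (not isolated)
12 | (3R,6E)-6,8-dimethyl-3-(propan-2-yl)nona-6,8-dien-1-yn-3-ol | C=C(C)/C=C(C)/CC[C@@](O)(C(C)C)C#C | intermediate
13 | (1E,3R,6E)-6,8-dimethyl-3-(propan-2-yl)-1-(4,4,5,5-tetramethyl-1,3,2-dioxaborolan-2-yl)nona-1,6,8-trien-3-ol | C=C(C)/C=C(C)/CC[C@@](O)(C(C)C)/C=C/B1OC(C)(C)C(C)(C)O1 | intermediate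
14 | C6-pinacolboryl trans-hydrindene cycloadduct (boron on the H face, C4–OH on the Me face) | CC1(C)OB(OC1(C)C)[C@H]2CC(C)=C[C@@]3(C)CC[C@@](O)(C(C)C)[C@H]23 | intermediate (not isolated)
15 | trans-hydrindene 4,6-diol (C8=C10 alkene, C4–OH on the Me face, C6–OH on the H face) | O[C@H]2CC(C)=C[C@@]3(C)CC[C@@](O)(C(C)C)[C@H]23 | intermediate
16 | vanillic acid | COc1cc(C(=O)O)ccc1O | starting material
17 | tert-butyldimethylsilyl 4-[(tert-butyldimethylsilyl)oxy]-3-methoxybenzoate | COc1cc(C(=O)O[Si](C)(C)C(C)(C)C)ccc1O[Si](C)(C)C(C)(C)C | intermediate (not isolated)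
18 | 4-[(tert-butyldimethylsilyl)oxy]-3-methoxybenzoic acid | COc1cc(C(=O)O)ccc1O[Si](C)(C)C(C)(C)C | intermediate
19 | C6 O-silyl vanillate of the trans-hydrindene diol | COc1cc(C(=O)O[C@H]2CC(C)=C[C@@]3(C)CC[C@@](O)(C(C)C)[C@H]23)ccc1O[Si](C)(C)C(C)(C)C | intermediate
20 | phenyl(tribromomethyl)mercury | BrC(Br)(Br)[Hg]c1ccccc1 | starting material
21 | dibromocyclopropane-fused trans-hydrindane O-silyl vanillate (CBr2 on the H face across C8–C10) | COc1cc(C(=O)O[C@H]2C[C@@]4(C)C(Br)(Br)[C@H]4[C@@]3(C)CC[C@@](O)(C(C)C)[C@H]23)ccc1O[Si](C)(C)C(C)(C)C | intermediate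
22 | 2-aryl-1,3-dioxan-2-ylium perchlorate bridging O6 and O8 of the 9-bromocycloheptene | COc1cc(C(=[O+]4)O[C@H]2C[C@]4(C)C(Br)=C[C@@]3(C)CC[C@@](O)(C(C)C)[C@H]23)ccc1O[Si](C)(C)C(C)(C)C.[O-]Cl(=O)(=O)=O | intermediate (not isolated)
23 | 9-bromo derivative of the O-silyl target | COc1cc(C(=O)O[C@H]2C[C@@](C)(O)C(Br)=C[C@@]3(C)CC[C@@](O)(C(C)C)[C@H]23)ccc1O[Si](C)(C)C(C)(C)C | intermediate
24 | O-silyl target | COc1cc(C(=O)O[C@H]2C[C@@](C)(O)C=C[C@@]3(C)CC[C@@](O)(C(C)C)[C@H]23)ccc1O[Si](C)(C)C(C)(C)C | intermediate
25 | CNP0243386.4 | COc1cc(C(=O)O[C@H]2C[C@@](C)(O)C=C[C@@]3(C)CC[C@@](O)(C(C)C)[C@H]23)ccc1O | target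

Total step count: 13 (12 in the main line and 1 in the vanillate branch). Longest linear sequence: 12 steps (steps 1–7 and 9–13).

Steps most likely to fail

Step 11. The allyl cation may be taken by external water or lose a proton before the ester carbonyl engages, or the hemi-orthoester may collapse toward the tertiary oxygen so that the acyl group ends on C8–O. Fallback, setting out from diol 15 and coming back at 23: the secondary C6 hydroxyl is converted with Boc2O and DMAP into the tert-butyl carbonate F1. Carbene transfer from 20 gives the dibromocyclopropane F2. AgClO4 with CaCO3 in CH2Cl2 opens the cyclopropane, and the carbonate carbonyl captures C8 with loss of 2-methylpropene to give the cyclic carbonate F3. This locks the cis-1,3 relationship and rules out acyl migration. Methanolysis with K2CO3 in MeOH gives the bromo triol F4, and Steglich esterification with 18 at its only secondary hydroxyl returns to 23.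

Step 7. The tether may adopt the syn orientation and give the cis-fused adduct, C4 may control the diene face poorly, or a [1,5]-hydrogen shift of the inside-methyl diene may compete at 180 °C. Fallback, setting out from 13 and coming back at 21: acylative Suzuki coupling with acetyl chloride (Pd(PPh3)4, Cs2CO3, toluene) gives the E enone F5. Me2AlCl (2.2 equiv, CH2Cl2, −78 → −20 °C) promotes the Diels–Alder reaction at low temperature through the carbonyl-endo transition state, giving the trans-fused C6 methyl ketone F6. Carbene transfer from 20 gives the dibromocyclopropane F7. Baeyer–Villiger oxidation (CF3CO3H, Na2HPO4) with retention at C6 gives the acetate F8. Methanolysis gives the dibromocyclopropane diol F9, and Steglich esterification with 18 returns to 21.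

Step 5. The enantioselectivity of alkynylzinc addition to a ketone whose two alkyl groups differ only by branching may be insufficient. Fallback, setting out from 9 and coming back at 12: Horner–Wadsworth–Emmons reaction with triethyl phosphonoacetate and NaH, followed by chromatographic separation of the geometric isomers, gives the (2E)-enoate F10. DIBAL-H reduction gives the allylic alcohol F11. Sharpless epoxidation (Ti(OiPr)4, D-(−)-diisopropyl tartrate, t-BuOOH, molecular sieves, −20 °C) gives the epoxy alcohol F12. Appel chlorination (PPh3, CCl4) gives the epoxy chloride F13. n-BuLi (3 equiv, THF, −40 °C) then effects the double elimination that opens the epoxide and gives the propargylic alcohol 12 with C4 unchanged.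

Further compounds
F1 | step 11 | C6 tert-butyl carbonate of the trans-hydrindene diol | CC(C)(C)OC(=O)O[C@H]2CC(C)=C[C@@]3(C)CC[C@@](O)(C(C)C)[C@H]23
F2 | step 11 | dibromocyclopropane of the C6 tert-butyl carbonate | CC(C)(C)OC(=O)O[C@H]2C[C@@]4(C)C(Br)(Br)[C@H]4[C@@]3(C)CC[C@@](O)(C(C)C)[C@H]23
F3 | step 11 | cyclic carbonate bridging O6 and O8 of the 9-bromocycloheptene | O=C4O[C@H]2C[C@@](C)(O4)C(Br)=C[C@@]3(C)CC[C@@](O)(C(C)C)[C@H]23
F4 | step 11 | 9-bromo 4,6,8-triol | O[C@H]2C[C@@](C)(O)C(Br)=C[C@@]3(C)CC[C@@](O)(C(C)C)[C@H]23
F5 | step 7 | (3E,5R,8E)-5-hydroxy-8,10-dimethyl-5-(propan-2-yl)undeca-3,8,10-trien-2-one | CC(=O)/C=C/[C@](O)(C(C)C)CC/C(C)=C/C(C)=C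
F6 | step 7 | C6-acetyl trans-hydrindene (acetyl on the H face, C4–OH on the Me face) | CC(=O)[C@H]2CC(C)=C[C@@]3(C)CC[C@@](O)(C(C)C)[C@H]23
F7 | step 7 | dibromocyclopropane of the C6-acetyl hydrindene | CC(=O)[C@H]2C[C@@]4(C)C(Br)(Br)[C@H]4[C@@]3(C)CC[C@@](O)(C(C)C)[C@H]23
F8 | step 7 | C6 acetate of the dibromocyclopropane diol | CC(=O)O[C@H]2C[C@@]4(C)C(Br)(Br)[C@H]4[C@@]3(C)CC[C@@](O)(C(C)C)[C@H]23
F9 | step 7 | dibromocyclopropane-fused trans-hydrindane 4,6-diol | O[C@H]2C[C@@]4(C)C(Br)(Br)[C@H]4[C@@]3(C)CC[C@@](O)(C(C)C)[C@H]23
F10 | step 5 | ethyl (2E,6E)-6,8-dimethyl-3-(propan-2-yl)nona-2,6,8-trienoate | C=C(C)/C=C(C)/CC/C(C(C)C)=C\C(=O)OCC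
F11 | step 5 | (2E,6E)-6,8-dimethyl-3-(propan-2-yl)nona-2,6,8-trien-1-ol | C=C(C)/C=C(C)/CC/C(C(C)C)=C\CO
F12 | step 5 | [(2R,3R)-3-[(3E)-3,5-dimethylhexa-3,5-dien-1-yl]-3-(propan-2-yl)oxiran-2-yl]methanol | C=C(C)/C=C(C)/CC[C@]1(C(C)C)O[C@@H]1CO
F13 | step 5 | epoxy chloride of F12 (CH2Cl in place of CH2OH) | C=C(C)/C=C(C)/CC[C@]1(C(C)C)O[C@@H]1CCl
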